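## The problem

Target 22 is a 6H-isochromene-6,8(7H)-dione (azaphilone-type pyranoquinone). Isochromene numbering is used throughout: pyran ring O2/C1/C3/C4/C4a/C8a, carbocycle C4a–C5–C6–C7–C8–C8a.

- Every ring carbon except C1 is substituted, and C5–C8 are four contiguous oxygen-bearing carbons.
- The only stereocentre, C7 (R), is quaternary: methyl, butanoyloxy, and the two ring ketones C6 and C8. No other stereocentre can control it, so it must come from the chiral pool or a reagent. It cannot epimerise, but the 2-acyloxy-1,3-dicarbonyl unit is prone to retro-Claisen cleavage and acyl transfer under basic or nucleophilic conditions.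
- The chromophore is electrophilic at C1 (amines and hydroxide open the pyran), and the enolic 5-OH is acidic and oxidisable.
- There are three different hydroxyls: primary (free), enolic 5-OH (free), tertiary 7-OH (butyrate). Acylation must reach only the least reactive one.
- The 4-OMe group excludes the usual 2-alkynylbenzaldehyde precursor, because an alkyne carbon cannot carry the methoxy group. An aromatic 5,6,8-trioxygenated precursor would be a hydroxyquinol, which oxidants convert to a quinone instead of hydroxylating C7.
- The enabling feature: the heterocycle O2–C3(alkyl)=C4(OMe)–C4a(=C5)–C8a=C1H is a 3-methoxy-2-alkyl-4H-pyran-4-ylidene, i.e. maltol methyl ether whose carbonyl carbon C4a has become an exocyclic alkene. The chain C5–C6–C7–C8 with its four oxygens maps onto a 3-acyloxy-3-methylfuran-2,4-dione, in which O5 and C8 are tied as a lactone and C5 is the only enolisable carbon.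
- A C=S at C4a and a bromine at C5 therefore allow a sulfide contraction, which can form only the C4a=C5 bond.

## Retrosynthesis

**22 ⇒ 21.** Only the O–Si bond of the primary alcohol is cut. A silyl ether is chosen because it survives thionation, organomagnesium chemistry and amine bases, and is removed by fluoride under mildly acidic conditions that the pyranoquinone and the tertiary butyrate tolerate.

**21 ⇒ 19 (C8–C8a).** The carbocycle is opened at C8–C8a to give pyranylidene 19, which carries a vinyl iodide at C8a and a methyl ester at C8.
- This cut is preferred to C6–C7 or C7–C8 because it leaves the quaternary stereocentre and its butyrate untouched inside the chain.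
- The forward step is a halogen–magnesium exchange followed by 6-exo acylation (Parham-type).
- A metal at C8a is required: C8a of the neutral pyranylidene is only weakly nucleophilic, and any acid converts the ring to a pyrylium and removes that nucleophilicity.

**19 ⇒ 18 (temporary lactone).** The C8 ester and the 5-OH of 19 are joined retrosynthetically into enol lactone 18. The O5–C8 bond is not in the target.
- It serves three purposes: it masks the 5-OH, it stores C8 as an activated acyl group, and in the bromo ketone it makes C5 the only acidic carbon.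
- The lactone cannot pass its acyl group directly to C8a: the tetrahedral intermediate would be a 7-oxabicyclo[2.2.1]heptane with the C4a=C5 double bond at a bridgehead. It is therefore opened by methanol first.

**18 ⇒ 5 + 15 (C4a=C5, key disconnection).** The exocyclic double bond is cut into pyran-4-thione 5 and bromolactone 15.
- An external carbon nucleophile attacks a pyranone or pyrylium at C1 or C3 rather than at C4a. A temporary C–S bond delivers C5 to C4a and to no other carbon.
- The precursors are far simpler than 18: 5 is a monocyclic heterocycle with no stereocentre, and 15 is a five-membered lactone with one stereocentre.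
- The forward step must tolerate the vinyl iodide, the silyl ether and the butyrate, and needs only a tertiary amine and a phosphine.

**5 ⇒ 4 ⇒ 3 ⇒ 1 + 2.** The thione comes from pyranone 4, the iodide from electrophilic α-iodination of 3, and the side chain from lateral alkylation of commercial maltol methyl ether 1 with iodide 2. The 4-methoxy group and the whole pyran ring are bought, not made.

**15 ⇒ 14 ⇒ 13 ⇒ 11 ⇒ 10 ⇒ 8 + 9; 8 ⇒ 6 + 7.** Bromide 15 comes from ketone bromination of 14, and the butyrate from acylation of hydroxy lactone 13 while it is the only hydroxyl in the molecule. Lactone 13 arises by translactonisation of dioxolanone 11, itself made by aldol addition of the enolate of 8 to aldehyde 9 followed by oxidation. Dioxolanone 8 is the pivalaldehyde acetal of (R)-lactic acid 6. The acetal carbon keeps the stereochemical information while C7 is planar (self-regeneration of stereocentres) and is cleaved when the lactone forms.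

## Roads not taken

**Alternative 1: oxidative dearomatisation of a 2-benzopyrylium (the obvious route).** Cut: the C7–O bond and the pyran ring. Forward: build a hexasubstituted benzaldehyde, cyclise it to the anhydrobase A1 of the 5,6,8-trihydroxy-4-methoxy-2-benzopyrylium, then hydroxylate C7 enantioselectively (copper–sparteine–O2 or a flavin monooxygenase) to A2, and butyrylate.
- The 4-methoxy group forbids the alkyne cycloisomerisation entry, so a 1,2-dicarbonyl side chain on a fully substituted arene is needed.
- The 5-OH/8-OH pair of A1 is a hydroquinone, so oxidation to the quinone competes directly with C7 hydroxylation.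
- A2 still needs acylation of the tertiary OH next to a more reactive enol.
- The chosen plan never passes through an aromatic carbocycle and installs the butyrate when no other hydroxyl exists.

**Alternative 2: aldol condensation onto a 3-acyl-4-pyranone.** Cut: C4a=C5, with C5 as a free enol nucleophile. Forward: acid- or base-mediated closure of keto alcohol A3 onto the pyranone carbonyl.
- In A3 the C5 enol reaches C1 and C4a through six-membered transition states of the same type. C1 is the β-carbon of two carbonyls and the usual site of attack, while the pyranone carbonyl is the least electrophilic position.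
- Base opens the pyranone, and the 2-acyloxy-1,3-diketone undergoes retro-Claisen cleavage.
- The chosen plan removes the regiochemical question with the sulfur tether.

**Alternative 3: NHC-catalysed intramolecular cross-benzoin.** Cut: C7–C8, joining two carbonyl carbons by polarity reversal. Forward: keto aldehyde A4, chiral triazolium catalyst, to the tertiary ketol A5.
- The 1,2-diketone of A4 offers two acceptors: C7 gives the six-membered ring and C6 a five-membered ring, and the two ketols can interconvert by α-ketol shift.
- The aldehyde is a vinylogous formate and is deactivated towards the carbene.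
- A4, an enol ether of a vicinal tricarbonyl on a pyranylidene, is harder to make than the target.
- The tertiary butyrylation problem returns. Lactic acid supplies the stereocentre more cheaply and with certainty.

Key step: step 10

Assumption: the geometry of the exocyclic C4a=C5 bond in 18 and 19 is left undefined, because this strongly polarised (push–pull) bond is expected to rotate under the reaction conditions.

## Route

Step 1
Reactants: 1 3-methoxy-2-methyl-4H-pyran-4-one; 2 tert-butyl(2-iodoethoxy)dimethylsilane
Product: 3 2-[3-(tert-butyldimethylsilyloxy)propyl]-3-methoxy-4H-pyran-4-one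
Conditions: LiHMDS, THF, −78 °C; then 2, DMPU, −78 → −20 °C
Reagents that add atoms: none
Why: The 2-methyl group is vinylogously acidic; LiHMDS gives the extended enolate, which is C-alkylated at the exocyclic carbon by the primary iodide (lateral alkylation of a 2-methyl-4-pyranone); no stereocentre is formed.

Step 2
Reactants: 3 2-[3-(tert-butyldimethylsilyloxy)propyl]-3-methoxy-4H-pyran-4-one
Product: 4 2-[3-(tert-butyldimethylsilyloxy)propyl]-5-iodo-3-methoxy-4H-pyran-4-one
Conditions: I2, pyridine, CH2Cl2, 0 °C → rt
Reagents that add atoms: iodine, II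
Why: C5 is the α-carbon of the β-alkoxy enone and the only nucleophilic ring C–H; Johnson-type α-iodination (pyridine adds at C6, the enolate is iodinated, pyridine is eliminated) installs the future C8a handle without acid, so the silyl ether is safe.

Step 3
Reactants: 4 2-[3-(tert-butyldimethylsilyloxy)propyl]-5-iodo-3-methoxy-4H-pyran-4-one
Product: 5 2-[3-(tert-butyldimethylsilyloxy)propyl]-5-iodo-3-methoxy-4H-pyran-4-thione
Conditions: Lawesson's reagent, toluene, 80 °C
Reagents that add atoms: Lawesson's reagent, COc1ccc(cc1)P1(=S)SP(=S)(S1)c1ccc(OC)cc1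
Why: The doubly vinylogous pyranone carbonyl is the most electron-rich C=O and is thionated cleanly to the stable 4H-pyran-4-thione; vinyl iodide, enol ether and silyl ether are inert to the reagent.

Step 4
Reactants: 6 (R)-lactic acid; 7 pivalaldehyde
Product: 8 (2R,5R)-2-tert-butyl-5-methyl-1,3-dioxolan-4-one
Conditions: cat. TsOH, cat. H2SO4, pentane, reflux (Dean–Stark); recrystallisation at −78 °C
Reagents that add atoms: none
Why: Seebach acetalisation; the cis acetal is expected to predominate and is purified by crystallisation, so the new acetal stereocentre is set by the lactic acid stereocentre and stores its chirality for the next step.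

Step 5
Reactants: 8 (2R,5R)-2-tert-butyl-5-methyl-1,3-dioxolan-4-one; 9 (benzyloxy)acetaldehyde
Product: 10 (2R,5S)-5-[2-(benzyloxy)-1-hydroxyethyl]-2-tert-butyl-5-methyl-1,3-dioxolan-4-one (carbinol epimers)
Conditions: LDA, THF, −78 °C; then 9, −78 °C; AcOH quench
Reagents that add atoms: none
Why: Aldol addition of the planar lithium enolate occurs on the face opposite the tert-butyl group (self-regeneration of stereocentres), so the new C–C bond replaces the original H with retention and fixes the future C7; the carbinol configuration is irrelevant because it is oxidised next.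

Step 6
Reactants: 10 (2R,5S)-5-[2-(benzyloxy)-1-hydroxyethyl]-2-tert-butyl-5-methyl-1,3-dioxolan-4-one
Product: 11 (2R,5S)-5-[(benzyloxy)acetyl]-2-tert-butyl-5-methyl-1,3-dioxolan-4-one
Conditions: Dess–Martin periodinane, CH2Cl2, rt
Reagents that add atoms: none
Why: Dess–Martin oxidation converts the hindered secondary alcohol to the ketone (future C6) under neutral conditions that avoid retro-aldol cleavage; the quaternary centre cannot epimerise.

Step 7
Reactants: 11 (2R,5S)-5-[(benzyloxy)acetyl]-2-tert-butyl-5-methyl-1,3-dioxolan-4-one
Product: 13 (3S)-3-hydroxy-3-methylfuran-2,4(3H,5H)-dione, via hydroxy ketone 12 (not isolated)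
Conditions: H2 (1 atm), Pd/C, EtOAc, rt; then cat. CSA, rt; evaporation
Reagents that add atoms: none
Why: Hydrogenolysis frees the primary alcohol, which attacks the acylal carbonyl (5-exo-trig translactonisation) and expels the hemiacetal as volatile pivalaldehyde, releasing the tertiary OH; the temporary acetal is removed without touching the quaternary centre.

Step 8
Reactants: 13 (3S)-3-hydroxy-3-methylfuran-2,4(3H,5H)-dione
Product: 14 (3S)-3-methyl-2,4-dioxotetrahydrofuran-3-yl butanoate
Conditions: (n-PrCO)2O, cat. Sc(OTf)3, MeCN, −20 → 0 °C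
Reagents that add atoms: butanoic anhydride, CCCC(=O)OC(=O)CCC
Why: Lewis-acid-catalysed acylation of a tertiary alcohol with an anhydride; 13 has a single hydroxyl, so the butyrate is placed with no selectivity problem, and non-basic conditions avoid retro-Claisen or α-ketol reactions of the hydroxy-β-keto lactone.

Step 9
Reactants: 14 (3S)-3-methyl-2,4-dioxotetrahydrofuran-3-yl butanoate
Product: 15 (3S)-5-bromo-3-methyl-2,4-dioxotetrahydrofuran-3-yl butanoate (C5 epimers)
Conditions: Br2, cat. HBr/AcOH, CH2Cl2, 0 °C → rt; volatiles removed, used crude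
Reagents that add atoms: bromine, BrBr
Why: C5 is the only enolisable carbon (C3 is quaternary), so acid-catalysed ketone α-bromination is regiospecific and gives an α-bromo-α-acyloxy ketone of the 3-bromophthalide type; the C5 configuration does not matter because C5 becomes sp2 in step 10.

Step 10
Reactants: 5 2-[3-(tert-butyldimethylsilyloxy)propyl]-5-iodo-3-methoxy-4H-pyran-4-thione; 15 (3S)-5-bromo-3-methyl-2,4-dioxotetrahydrofuran-3-yl butanoate
Product: 18 (3S)-5-{2-[3-(tert-butyldimethylsilyloxy)propyl]-5-iodo-3-methoxy-4H-pyran-4-ylidene}-3-methyl-2,4-dioxotetrahydrofuran-3-yl butanoate, via alkylthiopyrylium bromide 16 (not isolated), via spiro-thiirane 17 (not isolated)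
Conditions: MeCN, 0 °C → rt (S-alkylation); then PPh3, i-Pr2NEt, rt
Reagents that add atoms: none
Why: The soft thione sulfur of 5 displaces bromide from the α-bromo ketone 15 to give the 4-(alkylthio)pyrylium salt 16. Hünig's base then removes the C5–H, which is now strongly acidic (α to C6=O, to the cationic sulfur and to the lactone oxygen), and the enolate carbon attacks the one pyrylium carbon it can reach, C4a, closing the spiro-thiirane 17 (3-exo-trig onto the C4a–S+ unit). Triphenylphosphine removes sulfur from the thiirane and leaves the C4a=C5 double bond of 18. This is an Eschenmoser sulfide contraction; the closest precedents are contractions of thioamides and vinylogous thioamides and the base-induced sulfur extrusion from 4-(phenacylthio)pyrylium salts. The selectivity needed is C–C bond formation at C4a and not at C1 or C3, where external carbon nucleophiles attack pyrylium and pyranone rings; the temporary C–S bond makes C4a the only carbon within reach. No stereocentre is created: the C5 epimers of 15 and both thiirane carbons end as sp2 centres, C7 is quaternary and cannot enolise, and the alkene geometry is inconsequential. Base is added only after S-alkylation so that 15 is never exposed to it, and the step joins the complete heterocycle to the complete C5–C8 chain with all its oxygen functions, the butyrate and the stereocentre in place.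

Step 11
Reactants: 18 (3S)-5-{2-[3-(tert-butyldimethylsilyloxy)propyl]-5-iodo-3-methoxy-4H-pyran-4-ylidene}-3-methyl-2,4-dioxotetrahydrofuran-3-yl butanoate
Product: 19 methyl (2S)-2-(butanoyloxy)-4-hydroxy-4-{2-[3-(tert-butyldimethylsilyloxy)propyl]-5-iodo-3-methoxy-4H-pyran-4-ylidene}-2-methyl-3-oxobutanoate
Conditions: MeOH, cat. Et3N, CH2Cl2, 0 °C
Reagents that add atoms: methanol, CO
Why: The enol lactone is an activated ester (its leaving group is a stabilised enolate) and is opened by methanol under amine catalysis, whereas the tertiary alkyl butyrate should not transesterify under these conditions; this frees the 5-OH and turns C8 into a methyl ester that can rotate towards C8a.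

Step 12
Reactants: 19 methyl (2S)-2-(butanoyloxy)-4-hydroxy-4-{2-[3-(tert-butyldimethylsilyloxy)propyl]-5-iodo-3-methoxy-4H-pyran-4-ylidene}-2-methyl-3-oxobutanoate
Product: 21 (7R)-3-[3-(tert-butyldimethylsilyloxy)propyl]-5-hydroxy-4-methoxy-7-methyl-6,8-dioxo-7,8-dihydro-6H-isochromen-7-yl butanoate, via vinylmagnesium species 20 (not isolated)
Conditions: i-PrMgCl·LiCl (2.2 equiv), THF, −40 → 0 °C; aq. citric acid work-up
Reagents that add atoms: none
Why: Parham-type cyclisation: the first equivalent deprotonates the enol, and the resulting magnesium enolate makes C1 and C6 poor electrophiles; the second performs iodine–magnesium exchange at C8a, and the vinylmagnesium attacks the C8 ester (6-exo-trig) to close the carbocycle as the ketone. Only the isomer with O5 on the C4 side can cyclise; chelation of the magnesium enolate by the C4 methoxy oxygen should favour it and rotation about the polarised C4a=C5 bond should replenish it. C7 is quaternary and unaffected.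

Step 13
Reactants: 21 (7R)-3-[3-(tert-butyldimethylsilyloxy)propyl]-5-hydroxy-4-methoxy-7-methyl-6,8-dioxo-7,8-dihydro-6H-isochromen-7-yl butanoate
Product: 22 (7R)-5-hydroxy-3-(3-hydroxypropyl)-4-methoxy-7-methyl-6,8-dioxo-7,8-dihydro-6H-isochromen-7-yl butanoate
Conditions: HF·pyridine, THF/pyridine, 0 °C → rt
Reagents that add atoms: none
Why: Fluoride-mediated cleavage of the primary silyl ether under mildly acidic conditions, which the nucleophile-sensitive pyranoquinone, the enol and the tertiary butyrate should tolerate; migration of the butyrate to O5 is not expected because it would turn an alkyl ester into a less stable enol ester.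

## Compound list

1 | 3-methoxy-2-methyl-4H-pyran-4-one (maltol methyl ether) | COC1=C(C)OC=CC1=O | starting material
2 | tert-butyl(2-iodoethoxy)dimethylsilane | CC(C)(C)[Si](C)(C)OCCI | starting material
3 | 2-[3-(tert-butyldimethylsilyloxy)propyl]-3-methoxy-4H-pyran-4-one | COC1=C(CCCO[Si](C)(C)C(C)(C)C)OC=CC1=O | intermediate
4 | 2-[3-(tert-butyldimethylsilyloxy)propyl]-5-iodo-3-methoxy-4H-pyran-4-one | COC1=C(CCCO[Si](C)(C)C(C)(C)C)OC=C(I)C1=O | intermediate
5 | 2-[3-(tert-butyldimethylsilyloxy)propyl]-5-iodo-3-methoxy-4H-pyran-4-thione | COC1=C(CCCO[Si](C)(C)C(C)(C)C)OC=C(I)C1=S | intermediate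
6 | (R)-lactic acid | C[C@@H](O)C(=O)O | starting material
7 | pivalaldehyde | CC(C)(C)C=O | starting material
8 | (2R,5R)-2-tert-butyl-5-methyl-1,3-dioxolan-4-one | C[C@H]1O[C@@H](C(C)(C)C)OC1=O | intermediate
9 | (benzyloxy)acetaldehyde | O=CCOCc1ccccc1 | starting material
10 | (2R,5S)-5-[2-(benzyloxy)-1-hydroxyethyl]-2-tert-butyl-5-methyl-1,3-dioxolan-4-one (carbinol epimers) | C[C@@]1(C(O)COCc2ccccc2)O[C@@H](C(C)(C)C)OC1=O | intermediate
11 | (2R,5S)-5-[(benzyloxy)acetyl]-2-tert-butyl-5-methyl-1,3-dioxolan-4-one | C[C@@]1(C(=O)COCc2ccccc2)O[C@@H](C(C)(C)C)OC1=O | intermediate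
12 | (2R,5S)-2-tert-butyl-5-(hydroxyacetyl)-5-methyl-1,3-dioxolan-4-one | C[C@@]1(C(=O)CO)O[C@@H](C(C)(C)C)OC1=O | intermediate (not isolated)
13 | (3S)-3-hydroxy-3-methylfuran-2,4(3H,5H)-dione | C[C@]1(O)C(=O)COC1=O | intermediate
14 | (3S)-3-methyl-2,4-dioxotetrahydrofuran-3-yl butanoate | CCCC(=O)O[C@]1(C)C(=O)OCC1=O | intermediate
15 | (3S)-5-bromo-3-methyl-2,4-dioxotetrahydrofuran-3-yl butanoate (C5 epimers) | CCCC(=O)O[C@]1(C)C(=O)OC(Br)C1=O | intermediate
16 | 4-{[(4S)-4-(butanoyloxy)-4-methyl-3,5-dioxotetrahydrofuran-2-yl]sulfanyl}-2-[3-(tert-butyldimethylsilyloxy)propyl]-5-iodo-3-methoxypyrylium bromide | COc1c(CCCO[Si](C)(C)C(C)(C)C)[o+]cc(I)c1SC1OC(=O)[C@@](C)(OC(=O)CCC)C1=O.[Br-] | intermediate (not isolated)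
17 | thiirane spiro-fused at C4 of the 4H-pyran of 5 and at C5 of the (3S)-lactone of 14 | COC1=C(CCCO[Si](C)(C)C(C)(C)C)OC=C(I)C12SC23OC(=O)[C@@](C)(OC(=O)CCC)C3=O | intermediate (not isolated)
18 | (3S)-5-{2-[3-(tert-butyldimethylsilyloxy)propyl]-5-iodo-3-methoxy-4H-pyran-4-ylidene}-3-methyl-2,4-dioxotetrahydrofuran-3-yl butanoate | CCCC(=O)O[C@]1(C)C(=O)OC(=C2C(I)=COC(CCCO[Si](C)(C)C(C)(C)C)=C2OC)C1=O | intermediate
19 | methyl (2S)-2-(butanoyloxy)-4-hydroxy-4-{2-[3-(tert-butyldimethylsilyloxy)propyl]-5-iodo-3-methoxy-4H-pyran-4-ylidene}-2-methyl-3-oxobutanoate | CCCC(=O)O[C@](C)(C(=O)OC)C(=O)C(O)=C1C(I)=COC(CCCO[Si](C)(C)C(C)(C)C)=C1OC | intermediate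
20 | bis(chloromagnesium) derivative of 19 (O5 enolate, C8a vinylmagnesium) | CCCC(=O)O[C@](C)(C(=O)OC)C(=O)C(O[Mg]Cl)=C1C([Mg]Cl)=COC(CCCO[Si](C)(C)C(C)(C)C)=C1OC | intermediate (not isolated)
21 | (7R)-3-[3-(tert-butyldimethylsilyloxy)propyl]-5-hydroxy-4-methoxy-7-methyl-6,8-dioxo-7,8-dihydro-6H-isochromen-7-yl butanoate | CCCC(=O)O[C@]1(C)C(=O)C2=COC(CCCO[Si](C)(C)C(C)(C)C)=C(OC)C2=C(O)C1=O | intermediate
22 | (7R)-5-hydroxy-3-(3-hydroxypropyl)-4-methoxy-7-methyl-6,8-dioxo-7,8-dihydro-6H-isochromen-7-yl butanoate | CCCC(=O)O[C@]1(C)C(=O)C2=COC(CCCO)=C(OC)C2=C(O)C1=O | target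

## Step count and least certain steps

Total steps: 13. Longest linear sequence: 10 steps (steps 4–13, from (R)-lactic acid 6). The pyran branch (steps 1–3) joins at step 10.

**Step 10 (key step).** The most likely failure is bromophilic attack of the thione sulfur on 15 (transfer of Br+ and loss of the electrophile) instead of substitution at carbon. Sulfur extrusion may also stall, because the thiirane and the alkene are flanked by the iodine and the methoxy group, and 15 may decompose if base meets it before S-alkylation is complete. Fallback, from 5 and 14, returning at 18: thione 5 is S-methylated with methyl triflate to 2-[3-(tert-butyldimethylsilyloxy)propyl]-5-iodo-3-methoxy-4-(methylsulfanyl)pyrylium triflate F1. The lithium enolate of 14 (LiHMDS, −78 °C) is added to it, and addition at C4 followed by loss of methanethiol gives 18. This is the known condensation of 4-alkylthiopyrylium salts with C–H acids; it gives up the intramolecular delivery and therefore carries the C1/C4a regiochemical risk that the main step avoids.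

**Step 12.** Iodine–magnesium exchange on the electron-rich vinyl iodide may be slower than intermolecular addition of the Grignard reagent to the ester or ketone. The vinylmagnesium, which has the ring oxygen β and anti, may open the pyran by β-elimination. The reactive C4a=C5 isomer may be poorly populated because iodine is bulkier than methoxy, and the butyrate may be attacked. Fallback, from 18, returning at 22:
- The lactone is opened with ethanethiol/Et3N to S-ethyl (2S)-2-(butanoyloxy)-4-hydroxy-4-{2-[3-(tert-butyldimethylsilyloxy)propyl]-5-iodo-3-methoxy-4H-pyran-4-ylidene}-2-methyl-3-oxobutanethioate F2.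
- The enol is silylated (TESCl, imidazole) to its 4-O-triethylsilyl ether F3.
- Zinc insertion into the C–I bond (Zn, LiCl) and Pd-catalysed intramolecular Fukuyama coupling with the thioester give (7R)-3-[3-(tert-butyldimethylsilyloxy)propyl]-4-methoxy-7-methyl-6,8-dioxo-5-(triethylsilyloxy)-7,8-dihydro-6H-isochromen-7-yl butanoate F4.
- HF·pyridine removes both silyl groups to give 22.
The organozinc does not add to ketones or esters and is less prone to β-elimination.

**Step 9.** Over-bromination at C5 and HBr-promoted cleavage of the lactone or butyrate are the likely problems, and the α-bromo-α-acyloxy ketone is moisture-sensitive. Fallback, from 14, returning at 15: soft enolisation (TBSOTf, Et3N) gives (3S)-4-(tert-butyldimethylsilyloxy)-3-methyl-2-oxo-2,3-dihydrofuran-3-yl butanoate F5, which is brominated with one equivalent of NBS at −78 °C under neutral conditions to give 15.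

**Step 1.** Alkylation of the extended enolate by a β-silyloxy iodide may be sluggish, and E2 elimination of the iodide or dialkylation may compete. Fallback, from 1, returning at 3:
- Aldol addition of the same enolate to (tert-butyldimethylsilyloxy)acetaldehyde gives 2-[3-(tert-butyldimethylsilyloxy)-2-hydroxypropyl]-3-methoxy-4H-pyran-4-one F6.
- Mesylation and elimination (MsCl, Et3N; DBU) give (E)-2-[3-(tert-butyldimethylsilyloxy)prop-1-enyl]-3-methoxy-4H-pyran-4-one F7.
- Hydrogenation of the exocyclic alkene (H2, Pd/C) gives 3.

## Further compounds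

F1 | step 10 | 2-[3-(tert-butyldimethylsilyloxy)propyl]-5-iodo-3-methoxy-4-(methylsulfanyl)pyrylium trifluoromethanesulfonate | COc1c(CCCO[Si](C)(C)C(C)(C)C)[o+]cc(I)c1SC.[O-]S(=O)(=O)C(F)(F)F
F2 | step 12 | S-ethyl (2S)-2-(butanoyloxy)-4-hydroxy-4-{2-[3-(tert-butyldimethylsilyloxy)propyl]-5-iodo-3-methoxy-4H-pyran-4-ylidene}-2-methyl-3-oxobutanethioate | CCCC(=O)O[C@](C)(C(=O)SCC)C(=O)C(O)=C1C(I)=COC(CCCO[Si](C)(C)C(C)(C)C)=C1OC
F3 | step 12 | S-ethyl (2S)-2-(butanoyloxy)-4-{2-[3-(tert-butyldimethylsilyloxy)propyl]-5-iodo-3-methoxy-4H-pyran-4-ylidene}-2-methyl-3-oxo-4-(triethylsilyloxy)butanethioate | CCCC(=O)O[C@](C)(C(=O)SCC)C(=O)C(O[Si](CC)(CC)CC)=C1C(I)=COC(CCCO[Si](C)(C)C(C)(C)C)=C1OC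
F4 | step 12 | (7R)-3-[3-(tert-butyldimethylsilyloxy)propyl]-4-methoxy-7-methyl-6,8-dioxo-5-(triethylsilyloxy)-7,8-dihydro-6H-isochromen-7-yl butanoate | CCCC(=O)O[C@]1(C)C(=O)C2=COC(CCCO[Si](C)(C)C(C)(C)C)=C(OC)C2=C(O[Si](CC)(CC)CC)C1=O
F5 | step 9 | (3S)-4-(tert-butyldimethylsilyloxy)-3-methyl-2-oxo-2,3-dihydrofuran-3-yl butanoate | CCCC(=O)O[C@]1(C)C(=O)OC=C1O[Si](C)(C)C(C)(C)C
F6 | step 1 | 2-[3-(tert-butyldimethylsilyloxy)-2-hydroxypropyl]-3-methoxy-4H-pyran-4-one | COC1=C(CC(O)CO[Si](C)(C)C(C)(C)C)OC=CC1=O
F7 | step 1 | (E)-2-[3-(tert-butyldimethylsilyloxy)prop-1-enyl]-3-methoxy-4H-pyran-4-one | COC1=C(/C=C/CO[Si](C)(C)C(C)(C)C)OC=CC1=O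
A1 | alternative 1 | 3-[3-(tert-butyldimethylsilyloxy)propyl]-5,8-dihydroxy-4-methoxy-7-methyl-6H-isochromen-6-one (anhydrobase of the 5,6,8-trihydroxy-2-benzopyrylium) | COC1=C(CCCO[Si](C)(C)C(C)(C)C)OC=C2C1=C(O)C(=O)C(C)=C2O
A2 | alternative 1 | (7R)-3-[3-(tert-butyldimethylsilyloxy)propyl]-5,7-dihydroxy-4-methoxy-7-methyl-6H-isochromene-6,8(7H)-dione | C[C@@]1(O)C(=O)C2=COC(CCCO[Si](C)(C)C(C)(C)C)=C(OC)C2=C(O)C1=O
A3 | alternative 2 | (2R)-1-{6-[3-(tert-butyldimethylsilyloxy)propyl]-5-methoxy-4-oxo-4H-pyran-3-yl}-4-hydroxy-2-methyl-1,3-dioxobutan-2-yl butanoate | CCCC(=O)O[C@@](C)(C(=O)CO)C(=O)C1=COC(CCCO[Si](C)(C)C(C)(C)C)=C(OC)C1=O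
A4 | alternative 3 | 4-[1-(benzyloxy)-2,3-dioxobutylidene]-6-[3-(tert-butyldimethylsilyloxy)propyl]-5-methoxy-4H-pyran-3-carbaldehyde | CC(=O)C(=O)C(OCc1ccccc1)=C1C(C=O)=COC(CCCO[Si](C)(C)C(C)(C)C)=C1OC
A5 | alternative 3 | (7R)-5-(benzyloxy)-3-[3-(tert-butyldimethylsilyloxy)propyl]-7-hydroxy-4-methoxy-7-methyl-6H-isochromene-6,8(7H)-dione | C[C@@]1(O)C(=O)C2=COC(CCCO[Si](C)(C)C(C)(C)C)=C(OC)C2=C(OCc3ccccc3)C1=O
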